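**Plan**

1. Retrosynthesis: the eight benzyl and two tert-butyl helper groups come off first; then the bonds C2–C3 and C8a–C1 of the dihydronaphthalene are cut, which halves the target into two molecules of one protected rosmarinate; last, the aryl–vinyl bond (Mizoroki–Heck) and the acrylate ester bond are cut.
2. Enabling feature: C1, C2 and the 1-aryl ring (ring C) are one C6–C3 unit; C3, C4 and the benzo ring (ring A, C4a–C8a) are the other. Both are 4-hydroxycinnamates whose phenoxyl radicals carry spin at Cα, and C8a is the ring carbon ortho to the side chain, next to the C8 oxygen.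
3. Forward: bromophenol 5 and acrylate 9 of protected (R)-danshensu are joined to monomer 10; one oxidation joins two molecules of 10 at Cα–Cα′ (C2–C3) and closes ring B at C8a–C1; one Lewis-acid step then frees all ten positions.
4. Helpers: a tert-butyl group at C5 of the cinnamoyl ring blocks coupling at C5 and ring closure at C6 (it ends at C6 of ring A and C5′ of ring C) and leaves at the end by transfer to toluene; benzyl groups mask the other hydroxyl and carboxyl groups.
5. Stereochemistry: both lactate centres come from commercial sodium (R)-danshensu; C2 arises in the radical coupling under the influence of the (R)-ester groups, and C1 is set trans to it in the ring closure. Induction at C2 is expected to be weak, so the two trans diastereomers are separated at the stage of 13.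

Key step: step 7

Remark: the exocyclic C=C geometry of the transient quinone methides 11 and 12 is not fixed and is left open in their SMILES. C1–C8a refer to the dihydronaphthalene of the target; Cα, Cβ and ring positions C1–C6 refer to the cinnamoyl unit of 10. Rings D and E are the two danshensu catechol rings.

**Route**

Step 1
Reactants: 1 3-tert-butyl-2-hydroxybenzaldehyde
Product: 3 3-tert-butylbenzene-1,2-diol, via aryl formate 2 (not isolated)
Conditions: 30% H2O2, NaOH, THF/H2O, 0 °C → rt, argon; then aq. HCl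
Reagents that add atoms: hydrogen peroxide, OO
Why: Dakin oxidation: hydroperoxide adds to the ortho-hydroxy aldehyde, the aryl group migrates to oxygen, and the aryl formate 2 is hydrolysed in the alkaline medium to the catechol.

Step 2
Reactants: 3 3-tert-butylbenzene-1,2-diol
Product: 4 2-(benzyloxy)-6-tert-butylphenol
Conditions: BnBr (1.0 equiv), K2CO3, acetone, reflux, argon
Reagents that add atoms: benzyl bromide, BrCc1ccccc1
Why: Williamson ether synthesis with one equivalent of halide should alkylate only the unhindered hydroxyl, because the other one is shielded by the neighbouring tert-butyl group.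

Step 3
Reactants: 4 2-(benzyloxy)-6-tert-butylphenol
Product: 5 2-(benzyloxy)-4-bromo-6-tert-butylphenol
Conditions: NBS, MeCN, 0 °C
Reagents that add atoms: N-bromosuccinimide, O=C1CCC(=O)N1Br
Why: Electrophilic aromatic bromination should go para to the free hydroxyl, the only position activated by the phenol, since both ortho positions are substituted.

Step 4
Reactants: 6 sodium (2R)-3-(3,4-dihydroxyphenyl)-2-hydroxypropanoate (sodium (R)-danshensu)
Product: 7 benzyl (2R)-3-[3,4-bis(benzyloxy)phenyl]-2-hydroxypropanoate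
Conditions: BnBr (3.3 equiv), K2CO3, DMF, rt
Reagents that add atoms: benzyl bromide, BrCc1ccccc1
Why: SN2 benzylation of the carboxylate and the two phenoxides with carbonate as base leaves the far less acidic secondary alcohol free and does not touch the stereocentre.

Step 5
Reactants: 7 benzyl (2R)-3-[3,4-bis(benzyloxy)phenyl]-2-hydroxypropanoate; 8 acryloyl chloride
Product: 9 benzyl (2R)-3-[3,4-bis(benzyloxy)phenyl]-2-(prop-2-enoyloxy)propanoate
Conditions: Et3N, CH2Cl2, 0 °C
Reagents that add atoms: none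
Why: O-Acylation of the secondary alcohol by the acid chloride breaks no bond at the stereocentre, so the (R) configuration is kept.

Step 6
Reactants: 5 2-(benzyloxy)-4-bromo-6-tert-butylphenol; 9 benzyl (2R)-3-[3,4-bis(benzyloxy)phenyl]-2-(prop-2-enoyloxy)propanoate
Product: 10 benzyl (2R)-3-[3,4-bis(benzyloxy)phenyl]-2-{[(2E)-3-[3-(benzyloxy)-5-tert-butyl-4-hydroxyphenyl]prop-2-enoyl]oxy}propanoate
Conditions: Pd(OAc)2 (5 mol%), P(o-tol)3, Et3N, MeCN, 80 °C
Reagents that add atoms: none
Why: Mizoroki–Heck reaction: the aryl bromide adds to zerovalent palladium, syn insertion of the acrylate and syn β-hydride elimination give the (E)-cinnamate, and free bromophenols are tolerated.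

Step 7
Reactants: 10 (two molecules) benzyl (2R)-3-[3,4-bis(benzyloxy)phenyl]-2-{[(2E)-3-[3-(benzyloxy)-5-tert-butyl-4-hydroxyphenyl]prop-2-enoyl]oxy}propanoate
Product: 13 bis[(2R)-1-(benzyloxy)-3-[3,4-bis(benzyloxy)phenyl]-1-oxopropan-2-yl] (1R,2S)-8-(benzyloxy)-1-[3-(benzyloxy)-5-tert-butyl-4-hydroxyphenyl]-6-tert-butyl-7-hydroxy-1,2-dihydronaphthalene-2,3-dicarboxylate, via bis(quinone methide) 11 (not isolated), via mono(quinone methide) 12 (not isolated)
Conditions: FeCl3·6H2O (1.05 equiv per phenol), acetone/H2O 9:1, rt; chromatography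
Reagents that add atoms: none
Why: One-electron oxidation of each phenol by trivalent iron gives phenoxyl radicals with spin at Cα, two of which join Cα–Cα′ to the bis(quinone methide) 11; one half re-aromatises by loss of its Cα–H to the (E)-arylidene succinate 12, whose ring A then adds through its C2 to the remaining quinone methide carbon Cβ′ (acid-promoted intramolecular Friedel–Crafts alkylation) to give 13. The closest known reaction type is the FeCl3 dehydrodimerisation of sinapate and 5-substituted ferulate esters to 1-aryl-1,2-dihydronaphthalene-2,3-dicarboxylates. Ring B closes in a 6-exo-trig mode at the exocyclic quinone methide C=C. C2 is fixed in the radical–radical coupling, where the only bias is 1,4-induction from the two (R)-α-acyloxy ester groups, so both trans diastereomers must be expected and the (1R,2S) one is taken by chromatography (the fixed lactate centres make them diastereomers); C1 is then set trans to the C2 ester because the half-chair transition state keeps the quinone methide ring away from that ester, the trans product also being the more stable one. The step needs Cα–Cα′ coupling instead of coupling at C5 or at oxygen, and closure at C2 instead of C6: the tert-butyl group at C5 occupies that carbon, crowds the phenoxyl oxygen and makes attack at C6 impossible without a peri clash with the C1 aryl group, while the benzyl ethers keep rings D and E and the C3 oxygens out of the oxidation. Only one equivalent of oxidant per phenol is used so that 13 is not dehydrogenated to the naphthalene.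

Step 8
Reactants: 13 bis[(2R)-1-(benzyloxy)-3-[3,4-bis(benzyloxy)phenyl]-1-oxopropan-2-yl] (1R,2S)-8-(benzyloxy)-1-[3-(benzyloxy)-5-tert-butyl-4-hydroxyphenyl]-6-tert-butyl-7-hydroxy-1,2-dihydronaphthalene-2,3-dicarboxylate
Product: 14 (2R,2′R)-2,2′-{[(1R,2S)-1-(3,4-dihydroxyphenyl)-7,8-dihydroxy-1,2-dihydronaphthalene-2,3-dicarbonyl]bis(oxy)}bis[3-(3,4-dihydroxyphenyl)propanoic acid] (CNP0244800.2)
Conditions: AlCl3 (excess), MeNO2, toluene, 0 °C → rt; then aq. HCl, reversed-phase chromatography
Reagents that add atoms: none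
Why: AlCl3 should ionise the eight O–benzyl bonds (ethers and esters) and, by ipso protonation ortho to the free hydroxyl groups, expel both tert-butyl groups as cations that toluene traps (Lewis-acid debenzylation with an arene scavenger and retro-Friedel–Crafts trans-tert-butylation of a positional protecting group), while the secondary alkyl–oxygen bonds of the lactate esters, flanked by a carboxyl group, do not ionise and C1 and C2 are not touched.

**Compound list**

1 | 3-tert-butyl-2-hydroxybenzaldehyde | CC(C)(C)c1cccc(C=O)c1O | starting material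
2 | 3-tert-butyl-2-hydroxyphenyl formate | CC(C)(C)c1cccc(OC=O)c1O | intermediate
3 | 3-tert-butylbenzene-1,2-diol | CC(C)(C)c1cccc(O)c1O | intermediate
4 | 2-(benzyloxy)-6-tert-butylphenol | CC(C)(C)c1cccc(OCc2ccccc2)c1O | intermediate
5 | 2-(benzyloxy)-4-bromo-6-tert-butylphenol | CC(C)(C)c1cc(Br)cc(OCc2ccccc2)c1O | intermediate
6 | sodium (2R)-3-(3,4-dihydroxyphenyl)-2-hydroxypropanoate | O[C@H](Cc1ccc(O)c(O)c1)C(=O)[O-].[Na+] | starting material
7 | benzyl (2R)-3-[3,4-bis(benzyloxy)phenyl]-2-hydroxypropanoate | O[C@H](Cc1ccc(OCc2ccccc2)c(OCc2ccccc2)c1)C(=O)OCc1ccccc1 | intermediate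
8 | acryloyl chloride | C=CC(Cl)=O | starting material
9 | benzyl (2R)-3-[3,4-bis(benzyloxy)phenyl]-2-(prop-2-enoyloxy)propanoate | C=CC(=O)O[C@H](Cc1ccc(OCc2ccccc2)c(OCc2ccccc2)c1)C(=O)OCc1ccccc1 | intermediate
10 | benzyl (2R)-3-[3,4-bis(benzyloxy)phenyl]-2-{[(2E)-3-[3-(benzyloxy)-5-tert-butyl-4-hydroxyphenyl]prop-2-enoyl]oxy}propanoate | O=C(/C=C/c1cc(OCc2ccccc2)c(O)c(C(C)(C)C)c1)O[C@H](Cc1ccc(OCc2ccccc2)c(OCc2ccccc2)c1)C(=O)OCc1ccccc1 | intermediate
11 | bis[(2R)-1-(benzyloxy)-3-[3,4-bis(benzyloxy)phenyl]-1-oxopropan-2-yl] (2S,3S)-2,3-bis{[3-(benzyloxy)-5-tert-butyl-4-oxocyclohexa-2,5-dien-1-ylidene]methyl}butanedioate | O=C1C(OCc2ccccc2)=CC(=C[C@@H]([C@H](C=C2C=C(OCc3ccccc3)C(=O)C(C(C)(C)C)=C2)C(=O)O[C@H](Cc2ccc(OCc3ccccc3)c(OCc3ccccc3)c2)C(=O)OCc2ccccc2)C(=O)O[C@H](Cc2ccc(OCc3ccccc3)c(OCc3ccccc3)c2)C(=O)OCc2ccccc2)C=C1C(C)(C)C | intermediate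
12 | bis[(2R)-1-(benzyloxy)-3-[3,4-bis(benzyloxy)phenyl]-1-oxopropan-2-yl] (2E,3S)-2-{[3-(benzyloxy)-5-tert-butyl-4-hydroxyphenyl]methylidene}-3-{[3-(benzyloxy)-5-tert-butyl-4-oxocyclohexa-2,5-dien-1-ylidene]methyl}butanedioate | O=C1C(OCc2ccccc2)=CC(=C[C@@H](/C(C(=O)O[C@H](Cc2ccc(OCc3ccccc3)c(OCc3ccccc3)c2)C(=O)OCc2ccccc2)=C\c2cc(OCc3ccccc3)c(O)c(C(C)(C)C)c2)C(=O)O[C@H](Cc2ccc(OCc3ccccc3)c(OCc3ccccc3)c2)C(=O)OCc2ccccc2)C=C1C(C)(C)C | intermediate
13 | bis[(2R)-1-(benzyloxy)-3-[3,4-bis(benzyloxy)phenyl]-1-oxopropan-2-yl] (1R,2S)-8-(benzyloxy)-1-[3-(benzyloxy)-5-tert-butyl-4-hydroxyphenyl]-6-tert-butyl-7-hydroxy-1,2-dihydronaphthalene-2,3-dicarboxylate | O=C(O[C@H](Cc1ccc(OCc2ccccc2)c(OCc2ccccc2)c1)C(=O)OCc1ccccc1)C1=Cc2cc(C(C)(C)C)c(O)c(OCc3ccccc3)c2[C@@H](c2cc(OCc3ccccc3)c(O)c(C(C)(C)C)c2)[C@@H]1C(=O)O[C@H](Cc1ccc(OCc2ccccc2)c(OCc2ccccc2)c1)C(=O)OCc1ccccc1 | intermediate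
14 | (2R,2′R)-2,2′-{[(1R,2S)-1-(3,4-dihydroxyphenyl)-7,8-dihydroxy-1,2-dihydronaphthalene-2,3-dicarbonyl]bis(oxy)}bis[3-(3,4-dihydroxyphenyl)propanoic acid] | O=C(O[C@H](Cc1ccc(O)c(O)c1)C(=O)O)C1=Cc2ccc(O)c(O)c2[C@@H](c2ccc(O)c(O)c2)[C@@H]1C(=O)O[C@H](Cc1ccc(O)c(O)c1)C(=O)O | target

**Summary**

Total step count: 8. Longest linear sequence: 6 steps (steps 1, 2, 3, 6, 7, 8).

Steps most likely to fail:

1. Step 7 – poor facial selectivity in the radical–radical coupling. The induction from the lactate-type esters is weak, so the (1R,2S) diastereomer may form as the minor component or be hard to separate. The fallback sets out from 5 and 8 and comes back at 13. (S)-4-Benzyloxazolidin-2-one is N-acylated with 8 (n-BuLi, THF, −78 °C) to (S)-3-acryloyl-4-benzyloxazolidin-2-one F1. Mizoroki–Heck coupling of F1 with 5 should give (S)-4-benzyl-3-[(2E)-3-[3-(benzyloxy)-5-tert-butyl-4-hydroxyphenyl]prop-2-enoyl]oxazolidin-2-one F2. Oxidation of F2 with FeCl3·6H2O, now an auxiliary-controlled oxidative phenol coupling in which the 4-benzyl group of the imide shields one face of Cα, should give the bis-imide (1R,2S)-dihydronaphthalene F3; the (R)-auxiliary is taken instead if a model run shows the opposite sense. Cleavage with LiOH/H2O2 (THF/H2O, 0 °C) should free (1R,2S)-8-(benzyloxy)-1-[3-(benzyloxy)-5-tert-butyl-4-hydroxyphenyl]-6-tert-butyl-7-hydroxy-1,2-dihydronaphthalene-2,3-dicarboxylic acid F4. Twofold Steglich esterification of F4 with 7 (EDC·HCl, DMAP, CH2Cl2) returns to 13; any epimerisation at C2 should correct itself toward the more stable trans isomer.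

2. Step 8 – acid-induced side reactions during the long exposure needed to cleave ten groups of two kinds in one pot. These are re-benzylation of the catechol rings, loss of ring C from C1 with aromatisation, and cleavage of a lactate ester. The fallback sets out from 13 and comes back at 14, and separates the two cleavage chemistries. BCl3 with pentamethylbenzene (CH2Cl2, −78 °C) should remove the eight benzyl groups with a non-basic cation scavenger to give the 6,5′-di-tert-butyl derivative of the target F5. The free ortho-tert-butylcatechol rings of F5 should then lose their tert-butyl groups on short treatment with catalytic CF3SO3H in toluene at rt to give 14.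

3. Step 6 – slow oxidative addition to the electron-rich bromophenol. Prolonged heating with amine base could then erode the lactate stereocentre by enolisation or polymerise the acrylate. The fallback sets out from 4 and 7 and comes back at 10. Duff formylation of 4 (hexamethylenetetramine, AcOH, 110 °C; then aq. HCl) should give 3-(benzyloxy)-5-tert-butyl-4-hydroxybenzaldehyde F6. Heating 7 with Meldrum's acid (toluene, 100 °C) should give the malonic half ester 3-{[(2R)-1-(benzyloxy)-3-[3,4-bis(benzyloxy)phenyl]-1-oxopropan-2-yl]oxy}-3-oxopropanoic acid F7. Knoevenagel–Doebner condensation of F6 with F7 (pyridine, cat. piperidine, 60 °C) should deliver 10 with the (E) geometry.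

**Further compounds**

F1 | step 7 | (S)-3-acryloyl-4-benzyloxazolidin-2-one | C=CC(=O)N1C(=O)OC[C@@H]1Cc1ccccc1
F2 | step 7 | (S)-4-benzyl-3-[(2E)-3-[3-(benzyloxy)-5-tert-butyl-4-hydroxyphenyl]prop-2-enoyl]oxazolidin-2-one | O=C(/C=C/c1cc(OCc2ccccc2)c(O)c(C(C)(C)C)c1)N1C(=O)OC[C@@H]1Cc1ccccc1
F3 | step 7 | (4S,4′S)-3,3′-[(1R,2S)-8-(benzyloxy)-1-[3-(benzyloxy)-5-tert-butyl-4-hydroxyphenyl]-6-tert-butyl-7-hydroxy-1,2-dihydronaphthalene-2,3-dicarbonyl]bis(4-benzyloxazolidin-2-one) | O=C(N1C(=O)OC[C@@H]1Cc1ccccc1)C1=Cc2cc(C(C)(C)C)c(O)c(OCc3ccccc3)c2[C@@H](c2cc(OCc3ccccc3)c(O)c(C(C)(C)C)c2)[C@@H]1C(=O)N1C(=O)OC[C@@H]1Cc1ccccc1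
F4 | step 7 | (1R,2S)-8-(benzyloxy)-1-[3-(benzyloxy)-5-tert-butyl-4-hydroxyphenyl]-6-tert-butyl-7-hydroxy-1,2-dihydronaphthalene-2,3-dicarboxylic acid | OC(=O)C1=Cc2cc(C(C)(C)C)c(O)c(OCc3ccccc3)c2[C@@H](c2cc(OCc3ccccc3)c(O)c(C(C)(C)C)c2)[C@@H]1C(=O)O
F5 | step 8 | (2R,2′R)-2,2′-{[(1R,2S)-6-tert-butyl-1-(3-tert-butyl-4,5-dihydroxyphenyl)-7,8-dihydroxy-1,2-dihydronaphthalene-2,3-dicarbonyl]bis(oxy)}bis[3-(3,4-dihydroxyphenyl)propanoic acid] | O=C(O[C@H](Cc1ccc(O)c(O)c1)C(=O)O)C1=Cc2cc(C(C)(C)C)c(O)c(O)c2[C@@H](c2cc(O)c(O)c(C(C)(C)C)c2)[C@@H]1C(=O)O[C@H](Cc1ccc(O)c(O)c1)C(=O)O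
F6 | step 6 | 3-(benzyloxy)-5-tert-butyl-4-hydroxybenzaldehyde | CC(C)(C)c1cc(C=O)cc(OCc2ccccc2)c1O
F7 | step 6 | 3-{[(2R)-1-(benzyloxy)-3-[3,4-bis(benzyloxy)phenyl]-1-oxopropan-2-yl]oxy}-3-oxopropanoic acid | OC(=O)CC(=O)O[C@H](Cc1ccc(OCc2ccccc2)c(OCc2ccccc2)c1)C(=O)OCc1ccccc1
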